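## The problem

The target is a cis-fused drimane-type sesquiterpenyl ether of umbelliferone. With drimane numbering (used below for every intermediate), ring A is a 2,2-dimethylcyclohexanone (C3=O, C4 gem-dimethyl), ring B is a cyclohexene (C7=C8, methyl on C8), and C9 carries the CH2O-coumarin arm (C11). The SMILES gives 5S,9R,10S, so H-5 and the C10 methyl are cis and C11 is anti to the C10 methyl.

The hard part is the run C4(quaternary)–C5–C10(quaternary)–C9 with three contiguous stereocentres that cannot be corrected later. C5 is insulated from the ketone by C4, C10 is quaternary and C9 is not acidic, so all three must be set kinetically and in relation to each other. Ring A has no other stereocentre to relay chirality, so the absolute sense must come from a reagent or catalyst when the centres are made.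

The cis fusion rules out the usual drimane sources (chair–chair polyene cyclisation, sclareolide-type chiral pool, hydrogenation of Wieland–Miescher-derived octalones), which give the trans series. The C7=C8 bond must not drift to C8=C9 or the exocyclic position, so acidic or cationic conditions are excluded late in the route. The coumarin lactone does not tolerate hydride, hydroxide or strong Lewis acids, and C11 is a β-branched primary carbon.

The enabling feature: ring A is the 1,2-dihydro form of a blocked, non-aromatisable 6,6-dimethylcyclohexa-2,4-dienone (O=C3–C2=C1–C10=C5, C4 gem-dimethyl). Its γ,δ-bond C10=C5 is the ring-fusion bond, and the C7=C8 bond of ring B lies opposite to it. Ring B with C5, C10 and C9 is therefore the endo [4+2] adduct of an (E)-3-methylpenta-2,4-dienyl ether across C10=C5, an adduct that linear dienones deliver through a [4+2]/Cope cascade.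

## Retrosynthesis

**C11–O(aryl).** Target 16 is cut at the ether bond into keto alcohol 14 and umbelliferone 15 (Mitsunobu). This cut comes last because the coumarin would bind the Lewis acid of the key step and would not survive the conjugate reduction unchallenged. The forward reaction needs only substitution at a primary carbon under neutral conditions.

**C1–C2 saturation.** 14 comes from silyl ether 13, and 13 from enone 12 by conjugate reduction. Adding the C1=C2 bond costs one step and reveals the 6,6-dimethylcyclohex-2-enone that is the signature of a Cope product of a cyclohexa-2,4-dienone adduct.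

**C9–C10 by [3,3].** In 12 the bond C9–C10 is cut and C2–C7 is reconnected, giving the 7-alkenylbicyclo[2.2.2]oct-5-en-2-one 11. This is preferred to a direct Diels–Alder cut (C9–C10 and C5–C6 together) because the Cope shift makes the quaternary C10–C9 bond intramolecularly, with regiochemistry fixed by the C5–C6–C7 tether and stereochemistry fixed by the boat geometry. The forward reaction needs the alkenyl group on C7 to be endo.

**C5–C6 and C2–C7 by [4+2].** 11 is cut into dienone 7 (as the 4π partner through C2 and C5) and the terminal vinyl group of dienyl silyl ether 10. Both partners are achiral, flat and of similar size (C9 and C6 plus protecting group), and the ketone of 7 is already at C3. The forward reaction must select one face of 7, bond C6 to C5, and place the alkenyl residue endo.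

**Dienone 7.** 7 comes from β,γ-enone 5 by α,β-dehydrogenation (through silyl enol ether 6). 5 comes from 4-methylcyclohex-3-en-1-one 3 by α,α-dimethylation (through 4), and 3 from Birch reduction of 4-methylanisole 1 (through 2). The gem-dimethyl group serves twice: it is C4 of the target and it blocks aromatisation of 7.

**Diene 10.** 10 comes from dienol 9 by silylation, and 9 from commercial (E)-enynol 8 by semihydrogenation. The E geometry of C8=C9 is bought, not made.

## Roads not taken

**Alternative 1:** the most obvious cut is C4–C5 and C9–C10 by cation–olefin bicyclisation of an epoxy-farnesyl umbelliferyl ether. The forward key step is Lewis acid opening of epoxide A1 to the C3 alcohol A2, then oxidation to 16. The chosen plan is better for these reasons: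
- Cis fusion demands the 6Z olefin of A1, whose folding is less ordered than that of the all-E series.
- Termination by proton loss can give C7=C8, C8=C9 and exocyclic alkenes.
- The terminating olefin is deactivated by the allylic aryl ether.
- The only control element, the epoxide centre, needs its own asymmetric step and is then oxidised away.
- The coumarin must survive a strong Lewis acid.
In the chosen cascade the alkene position and all three centres follow from pericyclic geometry.

**Alternative 2:** cut C5–C6 and C9–C10 in one intermolecular Diels–Alder reaction with ring A as the 2π partner. The forward key step is addition of 10 to the cross-conjugated vinylogous ester A3 to give adduct A4, then hydride reduction and acid (Stork–Danheiser transposition) to 12. The chosen plan is better for these reasons: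
- A3 needs the enol ether on the hindered carbonyl of an unsymmetrical 1,3-dione, against the normal preference.
- Its reacting bond is α-methylated, flanked by a quaternary carbon and deactivated by the vinylogous ester.
- Orientation towards the 1,2-disubstituted diene rests on two opposed directing effects (CH2OR terminus against the C8 methyl).
- A chiral Lewis acid would face an enone with no α-C–H on the reacting side.
- The C1 oxygen is introduced only to be removed.
In the chosen plan 7 has the oxygen at C3 from the start and the C9–C10 bond is made by a tethered sigmatropic shift.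

**Alternative 3:** annulation logic from the Wieland–Miescher ketone A5. The forward key steps are deconjugative gem-dimethylation to A6, hydrogenation of C5=C6, and conversion of the C9 ketone into the CH(CH2OAr)/C8-methyl/C7=C8 array. The chosen plan is better for these reasons:
- Hydrogen must enter C5 on the face of the angular methyl, against the normal steric course, and there is no thermodynamic handle to correct it.
- The C9 ketone needs C8 methylation, one-carbon homologation, alkene placement and a kinetically controlled C9–H, well over twice the step count.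
- C9 would be set late and independently of C5 and C10.

Key step: step 6

Assumption: for step 6 one antipode of the prolinol-derived catalyst is taken, by extension of the accepted binding model for 2-cycloalkenones, to leave open the face of 7 on which C5 is Si; that antipode is assigned by a test reaction. Both catalyst antipodes are available, so only the sense depends on this, not the plan.

## Route

Step 1
Reactants: 1 4-methylanisole
Product: 3 4-methylcyclohex-3-en-1-one, via 1-methoxy-4-methylcyclohexa-1,4-diene 2 (not isolated)
Conditions: Li, NH3 (l), THF, t-BuOH, −78 → −33 °C; then (CO2H)2 (cat.), MeOH/H2O, rt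
Reagents that add atoms: water, O
Why: Birch reduction of an anisole leaves the methoxy- and methyl-bearing carbons unsaturated (1,4-diene); mild acid hydrolyses only the enol ether, so the trisubstituted alkene stays out of conjugation.

Step 2
Reactants: 3 4-methylcyclohex-3-en-1-one
Product: 5 2,2,4-trimethylcyclohex-3-en-1-one, via 2,4-dimethylcyclohex-3-en-1-one 4 (not isolated)
Conditions: t-BuOK (2.3 equiv), MeI (3 equiv), THF/t-BuOH, 0 °C → rt
Reagents that add atoms: iodomethane, CI
Why: The C2 hydrogens are both α to the ketone and allylic, so the extended dienolate forms under equilibrating conditions and is alkylated twice at the α-carbon (classical deconjugative α,α-dimethylation); any conjugated enone formed on the way returns to the same dienolate.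

Step 3
Reactants: 5 2,2,4-trimethylcyclohex-3-en-1-one
Product: 7 4,6,6-trimethylcyclohexa-2,4-dien-1-one, via trimethylsilyl dienol ether 6 (not isolated)
Conditions: LDA, THF, −78 °C; TMSCl; then Pd(OAc)2 (1.05 equiv), MeCN, rt; used at once or stored cold
Reagents that add atoms: none
Why: Only one α-carbon of 5 carries hydrogen, so enolisation is regiodefined, and Saegusa–Ito oxidation introduces the α,β-double bond at room temperature; the gem-dimethyl carbon makes the linear dienone non-aromatisable.

Step 4
Reactants: 8 (2E)-3-methylpent-2-en-4-yn-1-ol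
Product: 9 (2E)-3-methylpenta-2,4-dien-1-ol
Conditions: H2 (1 atm), Pd/CaCO3 poisoned with Pb(OAc)2, quinoline, EtOAc, 0 °C, stopped after one equivalent
Reagents that add atoms: none
Why: Lindlar semihydrogenation reduces the terminal alkyne of the conjugated enyne to the vinyl group and leaves the E trisubstituted alkene untouched.

Step 5
Reactants: 9 (2E)-3-methylpenta-2,4-dien-1-ol
Product: 10 {[(2E)-3-methylpenta-2,4-dien-1-yl]oxy}tri(propan-2-yl)silane
Conditions: TIPSCl, imidazole, CH2Cl2, 0 °C → rt
Reagents that add atoms: chlorotri(propan-2-yl)silane, CC(C)[Si](Cl)(C(C)C)C(C)C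
Why: Standard silylation of a primary alcohol; the bulky silyl group keeps the ether oxygen from competing for the cationic Lewis acid of step 6 and resists ionisation of the allylic C–O bond.

Step 6
Reactants: 7 4,6,6-trimethylcyclohexa-2,4-dien-1-one; 10 {[(2E)-3-methylpenta-2,4-dien-1-yl]oxy}tri(propan-2-yl)silane
Product: 12 (4aS,5R,8aS)-1,1,4a,6-tetramethyl-5-({[tri(propan-2-yl)silyl]oxy}methyl)-4a,5,8,8a-tetrahydronaphthalen-2(1H)-one, via bicyclo[2.2.2]octenone 11 (not isolated)
Conditions: the appropriate enantiomer of B-(o-tolyl)-diphenylprolinol oxazaborolidine (20 mol %), HNTf2 (18 mol %), 10 (2 equiv), slow addition of 7, CH2Cl2, −78 → −20 °C; then Et3N, solvent switch, toluene, 110 °C (sealed tube)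
Reagents that add atoms: none
Why: Proposed new method: the cationic boron Lewis acid should bind the C3 carbonyl of 7 on the lone pair syn to C2–H, because the C4 gem-dimethyl group blocks the other lone pair; this is the geometry of the known oxazaborolidinium-catalysed Diels–Alder reactions of 2-cycloalkenones, and the closest known reaction type for the cascade itself is the thermal [4+2] addition of cyclohexa-2,4-dienones (for example masked o-benzoquinones) to 1,3-dienes followed by Cope rearrangement to cis-decalins. The LUMO-lowered dienone should react as the 4π partner through C2 and C5 with the terminal C6=C7 bond of 10, the nucleophilic C6 going to the δ-carbon C5 (largest LUMO coefficient), so that the alkenyl residue sits on C7 next to C2; this first ring closure is a [4+2] cycloaddition giving 11. The alkenyl group is expected endo (under C1=C10) through secondary overlap between C9 and C10, the same interaction that later becomes the sigma bond. Heating then drives the [3,3] shift through the enforced boat transition state: C2–C7 breaks, C9–C10 forms, and ring B closes as a six-membered ring by sigmatropic rearrangement, driven by release of bicyclic strain and by conjugation of the new C1=C2 bond with the ketone. C5 is set by the catalyst-exposed face (C5 Si, C2 Re); C10 follows because C9 is tied to C5 through C6–C7–C8 and can only reach the same face, which gives the cis fusion; C9 follows from the E geometry of C8=C9 in the boat, which places C11 anti to the C10 methyl. The step needs periselectivity (dienone as diene, not C1=C2 as dienophile), regioselectivity (C6 to C5), endo selectivity and facial selectivity; these should be secured by the δ-selective LUMO of the locked s-cis dienone, the unhindered vinyl terminus, the endo rule and the catalyst, in that order. An exo or regioisomeric adduct cannot undergo this Cope shift and would be removed at the stage of 12.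

Step 7
Reactants: 12 (4aS,5R,8aS)-1,1,4a,6-tetramethyl-5-({[tri(propan-2-yl)silyl]oxy}methyl)-4a,5,8,8a-tetrahydronaphthalen-2(1H)-one
Product: 13 (4aS,5R,8aS)-1,1,4a,6-tetramethyl-5-({[tri(propan-2-yl)silyl]oxy}methyl)-3,4,4a,5,8,8a-hexahydronaphthalen-2(1H)-one
Conditions: [(Ph3P)CuH]6 (0.3 equiv), H2O (2 equiv), degassed toluene, rt
Reagents that add atoms: none
Why: Copper hydride conjugate reduction is 1,4-selective for enones and leaves the isolated trisubstituted C7=C8 bond and the silyl ether alone; the α′ gem-dimethyl group disfavours 1,2-attack. No stereocentre is formed or touched.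

Step 8
Reactants: 13 (4aS,5R,8aS)-1,1,4a,6-tetramethyl-5-({[tri(propan-2-yl)silyl]oxy}methyl)-3,4,4a,5,8,8a-hexahydronaphthalen-2(1H)-one
Product: 14 (4aS,5R,8aS)-5-(hydroxymethyl)-1,1,4a,6-tetramethyl-3,4,4a,5,8,8a-hexahydronaphthalen-2(1H)-one
Conditions: TBAF, THF, 0 °C → rt; aqueous work-up
Reagents that add atoms: none
Why: Fluoride cleavage of a primary silyl ether; C5 is not enolisable (C4 is quaternary), so the mild basicity cannot epimerise the ring fusion.

Step 9
Reactants: 14 (4aS,5R,8aS)-5-(hydroxymethyl)-1,1,4a,6-tetramethyl-3,4,4a,5,8,8a-hexahydronaphthalen-2(1H)-one; 15 umbelliferone (7-hydroxy-2H-chromen-2-one)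
Product: 16 7-{[(1R,4aS,8aS)-2,5,5,8a-tetramethyl-6-oxo-1,4,4a,5,6,7,8,8a-octahydronaphthalen-1-yl]methoxy}-2H-chromen-2-one
Conditions: PPh3, DIAD, THF, 0 °C → rt
Reagents that add atoms: none
Why: Mitsunobu etherification of a primary alcohol with an acidic phenol (pKa near 8) under neutral conditions that spare the ketone, the C7=C8 bond and the lactone; the reacting carbon C11 is not stereogenic, so C9 is untouched.

## Compound list

1 | 4-methylanisole (1-methoxy-4-methylbenzene) | COc1ccc(C)cc1 | starting material
2 | 1-methoxy-4-methylcyclohexa-1,4-diene | COC1=CCC(C)=CC1 | intermediate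
3 | 4-methylcyclohex-3-en-1-one | O=C1CCC(C)=CC1 | intermediate
4 | 2,4-dimethylcyclohex-3-en-1-one (racemic) | O=C1CCC(C)=CC1C | intermediate
5 | 2,2,4-trimethylcyclohex-3-en-1-one | O=C1CCC(C)=CC1(C)C | intermediate
6 | trimethyl[(4,6,6-trimethylcyclohexa-1,4-dien-1-yl)oxy]silane | C[Si](C)(C)OC1=CCC(C)=CC1(C)C | intermediate
7 | 4,6,6-trimethylcyclohexa-2,4-dien-1-one | O=C1C=CC(C)=CC1(C)C | intermediate
8 | (2E)-3-methylpent-2-en-4-yn-1-ol | C#C/C(C)=C/CO | starting material
9 | (2E)-3-methylpenta-2,4-dien-1-ol | C=C/C(C)=C/CO | intermediate
10 | {[(2E)-3-methylpenta-2,4-dien-1-yl]oxy}tri(propan-2-yl)silane | C=C/C(C)=C/CO[Si](C(C)C)(C(C)C)C(C)C | intermediate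
11 | (1S,4S,7S)-3,3,5-trimethyl-7-[(2E)-4-{[tri(propan-2-yl)silyl]oxy}but-2-en-2-yl]bicyclo[2.2.2]oct-5-en-2-one | O=C1C(C)(C)[C@H]2C[C@H](/C(C)=C/CO[Si](C(C)C)(C(C)C)C(C)C)[C@@H]1C=C2C | intermediate
12 | (4aS,5R,8aS)-1,1,4a,6-tetramethyl-5-({[tri(propan-2-yl)silyl]oxy}methyl)-4a,5,8,8a-tetrahydronaphthalen-2(1H)-one | CC1=CC[C@@H]2C(C)(C)C(=O)C=C[C@]2(C)[C@@H]1CO[Si](C(C)C)(C(C)C)C(C)C | intermediate
13 | (4aS,5R,8aS)-1,1,4a,6-tetramethyl-5-({[tri(propan-2-yl)silyl]oxy}methyl)-3,4,4a,5,8,8a-hexahydronaphthalen-2(1H)-one | CC1=CC[C@@H]2C(C)(C)C(=O)CC[C@]2(C)[C@@H]1CO[Si](C(C)C)(C(C)C)C(C)C | intermediate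
14 | (4aS,5R,8aS)-5-(hydroxymethyl)-1,1,4a,6-tetramethyl-3,4,4a,5,8,8a-hexahydronaphthalen-2(1H)-one | CC1=CC[C@@H]2C(C)(C)C(=O)CC[C@]2(C)[C@@H]1CO | intermediate
15 | umbelliferone (7-hydroxy-2H-chromen-2-one) | Oc1ccc2ccc(=O)oc2c1 | starting material
16 | 7-{[(1R,4aS,8aS)-2,5,5,8a-tetramethyl-6-oxo-1,4,4a,5,6,7,8,8a-octahydronaphthalen-1-yl]methoxy}-2H-chromen-2-one | CC1=CC[C@@H]2C(C)(C)C(=O)CC[C@]2(C)[C@@H]1COc1ccc2ccc(=O)oc2c1 | target

## Step count and least certain steps

Total: 9 steps. Longest linear sequence: 7 steps (steps 1, 2, 3, 6, 7, 8, 9).

**Step 6 (key step, proposed new method).** Most likely failures: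
- Facial selectivity may be poor because the reacting termini C2 and C5 lie partly outside the region the catalyst shields.
- The Lewis acid may promote self-dimerisation of 7.
- The diene may add across C1=C2 of 7 instead (normal-demand mode).
- 11 may undergo cycloreversion at the Cope temperature, returning achiral 7 and 10; an uncatalysed racemic cascade would then erode the enantiomeric purity.

Fallback in known chemistry, setting out from 9 and 7 and returning at 14, in which the protecting group is replaced by a resolving ester:
- Dienol 9 is esterified with (S)-2-methoxy-2-phenylacetic acid (EDC·HCl, DMAP, CH2Cl2, 0 °C) to the dienyl (S)-O-methylmandelate F1.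
- F1 and 7 are heated without catalyst (toluene, 80 → 150 °C, sealed tube). The thermal dienone [4+2]/Cope cascade passes through the (1S,4S,7S) bicyclo[2.2.2]octenone ester F2 and its (1R,4R,7R) diastereomer F3, neither isolated.
- The products are the cis-decalin enone ester F4 (4aS,5R,8aS) and its (4aR,5S,8aR) diastereomer F5, which are separated by chromatography or crystallisation.
- F4 is reduced with [(Ph3P)CuH]6 as in step 7 to the saturated keto ester F6, and methanolysis (K2CO3, MeOH, rt) releases 14.

**Step 2.** Over-alkylation at the second α-carbon and incomplete second methylation are likely under equilibrating conditions, since nothing but stoichiometry distinguishes the sites once C2 is quaternary. Fallback from 3, returning at 7, using kinetic enolates: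
- 3 is isomerised into conjugation (DBU cat., CH2Cl2) to 4-methylcyclohex-2-en-1-one F7.
- LDA/MeI at −78 °C methylates the α′-carbon to give 4,6-dimethylcyclohex-2-en-1-one F8; a second round gives 4,6,6-trimethylcyclohex-2-en-1-one F9.
- With the α′-position blocked, LDA/TMSCl removes the γ-hydrogen to give the silyl dienol ether F10, and Pd(OAc)2 (MeCN, rt) oxidises it to 7.

**Step 7.** Hydride delivery to C1 may be slow because C1 is next to the quaternary C10, so 1,2-reduction or incomplete conversion could take over. Fallback from 12, returning at 13: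
- Deliberate 1,2-reduction (NaBH4, CeCl3·7H2O, MeOH, −40 °C) gives the allylic alcohol F11 (either carbinol epimer).
- Redox isomerisation of the allylic alcohol with RuCl2(PPh3)3 (cat.), toluene, 80 °C gives the saturated ketone.

**Step 9.** Substitution at the β-branched C11 may be slow, letting alkylation of the reduced azodicarboxylate compete. Fallback from 14, returning at 16: the O–aryl bond is formed instead of the O–C11 bond by copper-promoted oxidative coupling (Chan–Lam type) of 14 with commercial (2-oxo-2H-chromen-7-yl)boronic acid (Cu(OAc)2, pyridine, 4 Å sieves, air, CH2Cl2, rt). No new intermediate is made.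

## Further compounds

F1 | step 6 | (2E)-3-methylpenta-2,4-dien-1-yl (2S)-2-methoxy-2-phenylacetate | C=C/C(C)=C/COC(=O)[C@@H](OC)c1ccccc1
F2 | step 6 | (2S)-2-methoxy-2-phenylacetate corresponding to 11, (1S,4S,7S)-bicyclo[2.2.2]octenone | O=C1C(C)(C)[C@H]2C[C@H](/C(C)=C/COC(=O)[C@@H](OC)c3ccccc3)[C@@H]1C=C2C
F3 | step 6 | (2S)-2-methoxy-2-phenylacetate of the (1R,4R,7R)-bicyclo[2.2.2]octenone (diastereomer of F2) | O=C1C(C)(C)[C@@H]2C[C@@H](/C(C)=C/COC(=O)[C@@H](OC)c3ccccc3)[C@H]1C=C2C
F4 | step 6 | [(1R,4aS,8aS)-2,5,5,8a-tetramethyl-6-oxo-1,4,4a,5,6,8a-hexahydronaphthalen-1-yl]methyl (2S)-2-methoxy-2-phenylacetate | CC1=CC[C@@H]2C(C)(C)C(=O)C=C[C@]2(C)[C@@H]1COC(=O)[C@@H](OC)c1ccccc1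
F5 | step 6 | [(1S,4aR,8aR)-2,5,5,8a-tetramethyl-6-oxo-1,4,4a,5,6,8a-hexahydronaphthalen-1-yl]methyl (2S)-2-methoxy-2-phenylacetate | CC1=CC[C@H]2C(C)(C)C(=O)C=C[C@@]2(C)[C@H]1COC(=O)[C@@H](OC)c1ccccc1
F6 | step 6 | [(1R,4aS,8aS)-2,5,5,8a-tetramethyl-6-oxo-1,4,4a,5,6,7,8,8a-octahydronaphthalen-1-yl]methyl (2S)-2-methoxy-2-phenylacetate | CC1=CC[C@@H]2C(C)(C)C(=O)CC[C@]2(C)[C@@H]1COC(=O)[C@@H](OC)c1ccccc1
F7 | step 2 | 4-methylcyclohex-2-en-1-one (racemic) | O=C1C=CC(C)CC1
F8 | step 2 | 4,6-dimethylcyclohex-2-en-1-one (racemic, mixture of diastereomers) | O=C1C=CC(C)CC1C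
F9 | step 2 | 4,6,6-trimethylcyclohex-2-en-1-one (racemic) | O=C1C=CC(C)CC1(C)C
F10 | step 2 | trimethyl[(4,6,6-trimethylcyclohexa-1,3-dien-1-yl)oxy]silane | C[Si](C)(C)OC1=CC=C(C)CC1(C)C
F11 | step 7 | (4aS,5R,8aS)-1,1,4a,6-tetramethyl-5-({[tri(propan-2-yl)silyl]oxy}methyl)-1,2,4a,5,8,8a-hexahydronaphthalen-2-ol (either C2 epimer) | CC1=CC[C@@H]2C(C)(C)C(O)C=C[C@]2(C)[C@@H]1CO[Si](C(C)C)(C(C)C)C(C)C
F0 | step 9 | none | none
A1 | alternative 1 | 7-{[(2E,6Z)-9-[(2S)-3,3-dimethyloxiran-2-yl]-3,7-dimethylnona-2,6-dien-1-yl]oxy}-2H-chromen-2-one | CC1(C)O[C@H]1CC/C(C)=C\CC/C(C)=C/COc1ccc2ccc(=O)oc2c1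
A2 | alternative 1 | 7-{[(1R,4aS,6S,8aS)-6-hydroxy-2,5,5,8a-tetramethyl-1,4,4a,5,6,7,8,8a-octahydronaphthalen-1-yl]methoxy}-2H-chromen-2-one | CC1=CC[C@@H]2C(C)(C)[C@@H](O)CC[C@]2(C)[C@@H]1COc1ccc2ccc(=O)oc2c1
A3 | alternative 2 | 3-methoxy-4,4,6-trimethylcyclohexa-2,5-dien-1-one | COC1=CC(=O)C(C)=CC1(C)C
A4 | alternative 2 | (4aR,8R,8aS)-3-methoxy-4,4,7,8a-tetramethyl-8-({[tri(propan-2-yl)silyl]oxy}methyl)-4a,5,8,8a-tetrahydronaphthalen-1(4H)-one | CC1=CC[C@@H]2C(C)(C)C(OC)=CC(=O)[C@]2(C)[C@@H]1CO[Si](C(C)C)(C(C)C)C(C)C
A5 | alternative 3 | (8aS)-8a-methyl-3,4,8,8a-tetrahydronaphthalene-1,6(2H,7H)-dione (Wieland–Miescher ketone) | C[C@]12CCC(=O)C=C1CCCC2=O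
A6 | alternative 3 | (8aS)-5,5,8a-trimethyl-3,5,8,8a-tetrahydronaphthalene-1,6(2H,7H)-dione | C[C@]12CCC(=O)C(C)(C)C1=CCCC2=O
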